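Everything rests on forming C5–C6 while unmasking the C9 ketone. Ring B (C1–C8–C7–C6–C5–C9) places the bridging C9 carbonyl 1,4 to C7 across C5–C6; that pattern results when a C6 carbenoid, tethered through C7 and C8 to quaternary C1, cyclopropanates the enol ether C9(OMe)=C5 and the donor–acceptor bond C6–C9 is then cleaved. In one operation an achiral Birch diene is desymmetrised, ring B is closed and C1 and C5 are set. The precursor is a 2,6-dimethoxycyclohexa-2,5-diene whose C1 bears prenyl and a CMe2–CO–CHN2 arm. Later steps turn C7 into the endo-prenyl methine, oxidise C4, geranylate C5 and aroylate C3.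

Key step: step 5

Remarks and assumptions
- Atom labels follow the bicyclo[3.3.1]nonane core of the target and are used for all intermediates. Ring A is C1–C2–C3–C4–C5–C9 and ring B is C1–C8–C7–C6–C5–C9. "Endo" at C7 means the face of ring B turned toward C3 of ring A.
- The target is an enolised β-triketone whose C2-OH and C4-OH enol forms interconvert; the C4-OH form is drawn.
- Configuration check: (1R,5R)-11 carries C1 and C5 in the sense the target needs, and the C7 prenyl group of the target is endo (7S). Descriptors at C1 and C5 change along the route only because substituent priorities change.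
- Which antipode of the bis(oxazoline) ligand gives (1R,5R)-11 cannot be predicted with confidence. The ligand of step 5, 2,2′-(propane-2,2-diyl)bis(4-tert-butyl-4,5-dihydro-1,3-oxazole), is defined as the enantiomer that gives this product; the first run shows the sense.
- Compound 1 is taken as a catalogue compound.
- Acids 4 and 7 carry enol ethers β to the carboxyl group and can lactonise under acid. They are to be liberated at pH 5 and 0 °C and used the same day.

Step 1
Reactants: 1 (2,6-dimethoxyphenyl)acetic acid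
Product: 3 2-(2,6-dimethoxyphenyl)-2-methylpropanoic acid, via methyl ester 2 (not isolated)
Conditions: NaH, MeI, THF/DMPU, 0 °C → rt; then KOH, MeOH/H2O, 80 °C; aq. HCl
Reagents that add atoms: iodomethane, CI (the two C-methyl groups and the transient ester methyl); potassium hydroxide, [K+].[OH-] (one carboxyl oxygen)
Why: Enolate alkylation followed by saponification: NaH forms the carboxylate, which is O-methylated, the benzylic position of the resulting arylacetate is C-methylated twice and stops at the quaternary carbon, and hydroxide then cleaves the hindered methyl ester under conditions the arene tolerates; no stereocentre is formed.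

Step 2
Reactants: 3 2-(2,6-dimethoxyphenyl)-2-methylpropanoic acid
Product: 4 2-(2,6-dimethoxycyclohexa-2,5-dien-1-yl)-2-methylpropanoic acid
Conditions: Li, NH3(l)/THF, t-BuOH, −78 °C; NH4Cl; aq. NaH2PO4 (pH 5), 0 °C
Reagents that add atoms: none
Why: Birch reduction: the 1,3-dimethoxyarene takes up two electrons and two protons so that both methoxy groups stay on double bonds (sp3 carbons at C1 and at the para carbon), the carboxylate is inert to Li/NH3, and the product is achiral.

Step 3
Reactants: 4 2-(2,6-dimethoxycyclohexa-2,5-dien-1-yl)-2-methylpropanoic acid; 5 prenyl bromide (1-bromo-3-methylbut-2-ene)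
Product: 7 2-[2,6-dimethoxy-1-(3-methylbut-2-en-1-yl)cyclohexa-2,5-dien-1-yl]-2-methylpropanoic acid, via dilithio dienyl anion 6 (not isolated)
Conditions: t-BuLi (2.2 equiv), THF/DMPU, −78 → −40 °C; 5, −78 → 0 °C; aq. NaH2PO4 (pH 5), 0 °C
Reagents that add atoms: tert-butyllithium, [Li]C(C)(C)C (lithium of 6 only)
Why: Alkylation of a cyclohexadienyl anion from a Birch diene: after the carboxylate forms, t-BuLi removes the doubly allylic C1–H (addition to the neopentyl-type carboxylate is slow at −78 °C), and the pentadienyl anion should react with the allylic bromide at its central carbon, which restores both enol ethers and gives the C1 quaternary centre next to C8; 7 keeps a mirror plane, so no stereocontrol is needed.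

Step 4
Reactants: 7 2-[2,6-dimethoxy-1-(3-methylbut-2-en-1-yl)cyclohexa-2,5-dien-1-yl]-2-methylpropanoic acid
Product: 9 1-diazo-3-[2,6-dimethoxy-1-(3-methylbut-2-en-1-yl)cyclohexa-2,5-dien-1-yl]-3-methylbutan-2-one, via acid chloride 8 (not isolated)
Conditions: Me2C=C(Cl)NMe2, CH2Cl2, 0 °C; then CH2N2 (excess), Et2O, 0 °C → rt
Reagents that add atoms: diazomethane, C=[N+]=[N-] (the CHN2 carbon and both nitrogens); 1-chloro-N,N,2-trimethylprop-1-en-1-amine, CC(C)=C(Cl)N(C)C (chlorine of 8 only)
Why: Acylation of diazomethane by an acid chloride (first half of an Arndt–Eistert sequence): the α-chloroenamine converts the acid to 8 without releasing HCl, which spares the two enol ethers, and excess diazomethane attacks the hindered carbonyl and removes the HCl formed as chloromethane; no stereocentre is involved.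

Step 5
Reactants: 9 1-diazo-3-[2,6-dimethoxy-1-(3-methylbut-2-en-1-yl)cyclohexa-2,5-dien-1-yl]-3-methylbutan-2-one
Product: 11 (1R,5R)-2-methoxy-8,8-dimethyl-1-(3-methylbut-2-en-1-yl)bicyclo[3.3.1]non-2-ene-7,9-dione, via donor–acceptor cyclopropane 10 (not isolated)
Conditions: [Cu(MeCN)4]PF6 (5 mol %), t-Bu-BOX (6 mol %, enantiomer giving (1R,5R)-11), CH2Cl2, rt, slow addition of 9; then MgI2 (1.5 equiv), Et2O, 0 °C → rt; aq. NaHCO3
Reagents that add atoms: none
Why: The carbenoid formed at C6 on monovalent copper by loss of N2 adds to the C9=C5 enol ether (bonds C6–C9 and C6–C5) to give 10, and MgI2 then binds the C7 ketone so that the push–pull bond C6–C9 breaks to a C9 oxocarbenium ion and a C6=C7 magnesium enolate, iodide removes the O-methyl group and work-up protonates C6. The closest known reaction type is the copper–bis(oxazoline)-catalysed asymmetric intramolecular cyclopropanation of α-diazo ketones on prochiral 1,5-dimethoxycyclohexa-1,4-dienes with subsequent opening of the donor–acceptor cyclopropane. Ring B (C5–C6–C7–C8–C1–C9) is the ring that remains: the cyclopentanone of 10 is closed 5-exo through C6–C9 and opened again, and the surviving C5–C6 bond amounts to a 6-endo closure onto the nucleophilic β-carbon of the enol ether. C1 and C5 are set in the same event, their absolute configuration by the chiral ligand, which decides which of the two enantiotopic enol ethers of the mirror-symmetric diene is attacked, and their relative configuration by the tether, which can only reach the ring face that carries it. The step needs enantiotopic-group selection (ligand), chemoselection for the enol ether over the prenyl alkene (five- against six-membered transition state, more electron-rich π bond, C8 gem-dimethyl group holding the carbenoid over the ring) and cleavage of C6–C9 instead of C5–C6 (only C9 bears the methoxy donor).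

Step 6
Reactants: 11 (1R,5R)-2-methoxy-8,8-dimethyl-1-(3-methylbut-2-en-1-yl)bicyclo[3.3.1]non-2-ene-7,9-dione
Product: 12 (1R,5R)-2-methoxy-8,8-dimethyl-7-methylidene-1-(3-methylbut-2-en-1-yl)bicyclo[3.3.1]non-2-en-9-one
Conditions: Cp2TiMe2 (1.5 equiv), toluene/THF, 65 °C, dark
Reagents that add atoms: dimethyltitanocene Cp2TiMe2, C[Ti](C)(C1C=CC=C1)C1C=CC=C1 (the methylidene carbon)
Why: Petasis methylenation: Cp2Ti=CH2 formed on heating undergoes [2+2] addition and cycloreversion at the C7 ketone without enolising C6, and it should prefer C7 over C9 because C9 is flanked by quaternary C1 and the C5 bridgehead and is screened on the ring B side by the axial C8 methyl group; C1 and C5 are untouched.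

Step 7
Reactants: 12 (1R,5R)-2-methoxy-8,8-dimethyl-7-methylidene-1-(3-methylbut-2-en-1-yl)bicyclo[3.3.1]non-2-en-9-one; 13 1-bromo-2-methylprop-1-ene
Product: 15 (1R,5S,7S)-2-methoxy-8,8-dimethyl-1,7-bis(3-methylbut-2-en-1-yl)bicyclo[3.3.1]non-2-en-9-one, via alkylborane 14 (not isolated)
Conditions: 9-BBN, THF, 0 °C → rt; then 13, PdCl2(dppf) (5 mol %), 3 M aq. NaOH, 50 °C
Reagents that add atoms: 9-borabicyclo[3.3.1]nonane (9-BBN), B1C2CCCC1CCC2 (boron of 14 only)
Why: Hydroboration followed by B-alkyl Suzuki–Miyaura coupling: 9-BBN adds boron to the terminal carbon of the 1,1-disubstituted alkene (the trisubstituted prenyl and enol-ether alkenes and the hindered C9 ketone react far more slowly) and delivers hydrogen to C7 from the exo face of ring B, the face turned away from the C2–C4 bridge of ring A, so that the borylmethyl arm ends endo (7S), and the alkylborane then couples with the vinyl bromide on zerovalent palladium to complete the prenyl group.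

Step 8
Reactants: 15 (1R,5S,7S)-2-methoxy-8,8-dimethyl-1,7-bis(3-methylbut-2-en-1-yl)bicyclo[3.3.1]non-2-en-9-one
Product: 16 (1R,5S,7S)-2-methoxy-8,8-dimethyl-1,7-bis(3-methylbut-2-en-1-yl)bicyclo[3.3.1]non-2-ene-4,9-dione
Conditions: Pd(OH)2/C (cat.), t-BuOOH, Cs2CO3, CH2Cl2, 0 °C → rt
Reagents that add atoms: tert-butyl hydroperoxide, CC(C)(C)OO (the C4 oxygen)
Why: Allylic C–H oxidation by a palladium-initiated tert-butylperoxyl radical chain: hydrogen abstraction is expected at C4, the only methylene whose radical is conjugated with the electron-rich C2=C3 enol ether, and the C4 peroxide collapses to the ketone (Kornblum–DeLaMare type) to give the vinylogous ester; C1, C5 and C7 are unchanged.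

Step 9
Reactants: 16 (1R,5S,7S)-2-methoxy-8,8-dimethyl-1,7-bis(3-methylbut-2-en-1-yl)bicyclo[3.3.1]non-2-ene-4,9-dione; 17 geranyl bromide ((2E)-1-bromo-3,7-dimethylocta-2,6-diene)
Product: 19 (1R,5S,7S)-5-[(2E)-3,7-dimethylocta-2,6-dien-1-yl]-2-methoxy-8,8-dimethyl-1,7-bis(3-methylbut-2-en-1-yl)bicyclo[3.3.1]non-2-ene-4,9-dione, via bridgehead organolithium 18 (not isolated)
Conditions: LiN(i-Pr)2, THF, −78 °C; 17, −78 → −20 °C
Reagents that add atoms: lithium diisopropylamide LiN(i-Pr)2, [Li]N(C(C)C)C(C)C (lithium of 18 only)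
Why: Bridgehead deprotonation and alkylation: C5–H lies between the C4 and C9 carbonyl groups and is the only acidic sp3 C–H (C1 is quaternary), the pyramidal bridgehead carbanion cannot invert inside the bicycle, and SN2 attack on the primary allylic bromide installs the geranyl group with retention at C5 and with the E alkene intact.

Step 10
Reactants: 20 3-hydroxybenzoic acid
Product: 22 3-[(tert-butyldimethylsilyl)oxy]benzoyl chloride, via bis-silyl derivative 21 (not isolated)
Conditions: TBSCl, imidazole, DMF/CH2Cl2, rt; then (COCl)2, DMF (cat.), CH2Cl2, 0 °C → rt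
Reagents that add atoms: tert-butyl(chloro)dimethylsilane, CC(C)(C)[Si](C)(C)Cl (the silyl groups); oxalyl chloride, ClC(=O)C(Cl)=O (the chlorine)
Why: Silylation and conversion of a silyl ester into an acid chloride: TBSCl/imidazole silylates the phenol and the carboxylic acid, and oxalyl chloride with catalytic DMF turns the silyl ester into the acyl chloride under neutral conditions while the aryl silyl ether stays in place.

Step 11
Reactants: 19 (1R,5S,7S)-5-[(2E)-3,7-dimethylocta-2,6-dien-1-yl]-2-methoxy-8,8-dimethyl-1,7-bis(3-methylbut-2-en-1-yl)bicyclo[3.3.1]non-2-ene-4,9-dione; 22 3-[(tert-butyldimethylsilyl)oxy]benzoyl chloride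
Product: 24 (1R,5R,7S)-3-{3-[(tert-butyldimethylsilyl)oxy]benzoyl}-5-[(2E)-3,7-dimethylocta-2,6-dien-1-yl]-2-methoxy-8,8-dimethyl-1,7-bis(3-methylbut-2-en-1-yl)bicyclo[3.3.1]non-2-ene-4,9-dione, via vinyllithium 23 (not isolated)
Conditions: lithium 2,2,6,6-tetramethylpiperidide, THF, −78 °C; 22, −78 → −40 °C
Reagents that add atoms: lithium 2,2,6,6-tetramethylpiperidide, [Li]N1C(C)(C)CCCC1(C)C (lithium of 23 only)
Why: Directed vinylic lithiation and acylation: with both bridgeheads quaternary, the hindered amide removes the C3 vinylic proton flanked by the C2 methoxy group and the C4 carbonyl, and the vinyllithium is acylated by the aroyl chloride; no stereocentre is touched.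

Step 12
Reactants: 24 (1R,5R,7S)-3-{3-[(tert-butyldimethylsilyl)oxy]benzoyl}-5-[(2E)-3,7-dimethylocta-2,6-dien-1-yl]-2-methoxy-8,8-dimethyl-1,7-bis(3-methylbut-2-en-1-yl)bicyclo[3.3.1]non-2-ene-4,9-dione
Product: 25 (1S,5S,7S)-5-[(2E)-3,7-dimethylocta-2,6-dien-1-yl]-4-hydroxy-3-(3-hydroxybenzoyl)-8,8-dimethyl-1,7-bis(3-methylbut-2-en-1-yl)bicyclo[3.3.1]non-3-ene-2,9-dione (CNP0236890.1)
Conditions: LiOH·H2O, 1,4-dioxane/H2O, 90 °C; then 1 M HCl to pH 3, 0 °C
Reagents that add atoms: lithium hydroxide, [Li+].[OH-] (the C2 oxygen)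
Why: Addition–elimination hydrolysis of a vinylogous ester with concurrent desilylation: hydroxide adds to C2, which is activated by both the C4 and the aroyl carbonyl groups, and expels methoxide to give a stabilised triketone enolate that resists retro-Claisen cleavage, hydroxide also cleaves the aryl silyl ether, and cold acidification gives the enol; C1 and C5 are quaternary and C7 is not enolisable, so all three stereocentres are retained.

Compound list
1 | (2,6-dimethoxyphenyl)acetic acid | COc1cccc(OC)c1CC(=O)O | starting material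
2 | methyl 2-(2,6-dimethoxyphenyl)-2-methylpropanoate | COC(=O)C(C)(C)c1c(OC)cccc1OC | intermediate
3 | 2-(2,6-dimethoxyphenyl)-2-methylpropanoic acid | OC(=O)C(C)(C)c1c(OC)cccc1OC | intermediate
4 | 2-(2,6-dimethoxycyclohexa-2,5-dien-1-yl)-2-methylpropanoic acid | OC(=O)C(C)(C)C1C(OC)=CCC=C1OC | intermediate
5 | prenyl bromide (1-bromo-3-methylbut-2-ene) | CC(C)=CCBr | starting material
6 | C1-lithiated lithium carboxylate of 4 (dilithio cyclohexadienyl anion) | [Li]OC(=O)C(C)(C)C1([Li])C(OC)=CCC=C1OC | intermediate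
7 | 2-[2,6-dimethoxy-1-(3-methylbut-2-en-1-yl)cyclohexa-2,5-dien-1-yl]-2-methylpropanoic acid | OC(=O)C(C)(C)C1(CC=C(C)C)C(OC)=CCC=C1OC | intermediate
8 | 2-[2,6-dimethoxy-1-(3-methylbut-2-en-1-yl)cyclohexa-2,5-dien-1-yl]-2-methylpropanoyl chloride | ClC(=O)C(C)(C)C1(CC=C(C)C)C(OC)=CCC=C1OC | intermediate
9 | 1-diazo-3-[2,6-dimethoxy-1-(3-methylbut-2-en-1-yl)cyclohexa-2,5-dien-1-yl]-3-methylbutan-2-one | COC1=CCC=C(OC)C1(CC=C(C)C)C(C)(C)C(=O)C=[N+]=[N-] | intermediate
10 | tricyclic donor–acceptor cyclopropane: cyclopropane C5–C6–C9 cis-fused to the cyclohexene C1–C2–C3–C4–C5–C9 (C2-OMe, C2=C3) and to the cyclopentanone C6–C7–C8–C1–C9 (C7=O, C8 Me2); OMe on C9, prenyl on C1 | COC1=CC[C@@H]2[C@@H]3C(=O)C(C)(C)[C@@]1(CC=C(C)C)[C@]23OC | intermediate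
11 | (1R,5R)-2-methoxy-8,8-dimethyl-1-(3-methylbut-2-en-1-yl)bicyclo[3.3.1]non-2-ene-7,9-dione | [C@H]12CC(=O)C(C)(C)[C@](CC=C(C)C)(C(OC)=CC1)C2=O | intermediate
12 | (1R,5R)-2-methoxy-8,8-dimethyl-7-methylidene-1-(3-methylbut-2-en-1-yl)bicyclo[3.3.1]non-2-en-9-one | [C@H]12CC(=C)C(C)(C)[C@](CC=C(C)C)(C(OC)=CC1)C2=O | intermediate
13 | 1-bromo-2-methylprop-1-ene | CC(C)=CBr | starting material
14 | (1R,5S,7S)-7-[(9-borabicyclo[3.3.1]nonan-9-yl)methyl]-2-methoxy-8,8-dimethyl-1-(3-methylbut-2-en-1-yl)bicyclo[3.3.1]non-2-en-9-one (borylmethyl arm endo) | [C@H]12C[C@H](CB3C4CCCC3CCC4)C(C)(C)[C@](CC=C(C)C)(C(OC)=CC1)C2=O | intermediate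
15 | (1R,5S,7S)-2-methoxy-8,8-dimethyl-1,7-bis(3-methylbut-2-en-1-yl)bicyclo[3.3.1]non-2-en-9-one (C7 prenyl endo) | [C@H]12C[C@H](CC=C(C)C)C(C)(C)[C@](CC=C(C)C)(C(OC)=CC1)C2=O | intermediate
16 | (1R,5S,7S)-2-methoxy-8,8-dimethyl-1,7-bis(3-methylbut-2-en-1-yl)bicyclo[3.3.1]non-2-ene-4,9-dione | [C@H]12C[C@H](CC=C(C)C)C(C)(C)[C@](CC=C(C)C)(C(OC)=CC1=O)C2=O | intermediate
17 | geranyl bromide ((2E)-1-bromo-3,7-dimethylocta-2,6-diene) | CC(C)=CCC/C(C)=C/CBr | starting material
18 | C5-lithio derivative of 16 (lithium at the bridgehead, configuration retained) | [Li][C@]12C[C@H](CC=C(C)C)C(C)(C)[C@](CC=C(C)C)(C(OC)=CC1=O)C2=O | intermediate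
19 | (1R,5S,7S)-5-[(2E)-3,7-dimethylocta-2,6-dien-1-yl]-2-methoxy-8,8-dimethyl-1,7-bis(3-methylbut-2-en-1-yl)bicyclo[3.3.1]non-2-ene-4,9-dione | CC(C)=CCC/C(C)=C/C[C@]12C[C@H](CC=C(C)C)C(C)(C)[C@](CC=C(C)C)(C(OC)=CC1=O)C2=O | intermediate
20 | 3-hydroxybenzoic acid | OC(=O)c1cccc(O)c1 | starting material
21 | tert-butyldimethylsilyl 3-[(tert-butyldimethylsilyl)oxy]benzoate | CC(C)(C)[Si](C)(C)OC(=O)c1cccc(O[Si](C)(C)C(C)(C)C)c1 | intermediate
22 | 3-[(tert-butyldimethylsilyl)oxy]benzoyl chloride | CC(C)(C)[Si](C)(C)Oc1cccc(C(Cl)=O)c1 | intermediate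
23 | C3-lithio derivative of 19 (vinyllithium between C2-OMe and C4=O) | CC(C)=CCC/C(C)=C/C[C@]12C[C@H](CC=C(C)C)C(C)(C)[C@](CC=C(C)C)(C(OC)=C([Li])C1=O)C2=O | intermediate
24 | (1R,5R,7S)-3-{3-[(tert-butyldimethylsilyl)oxy]benzoyl}-5-[(2E)-3,7-dimethylocta-2,6-dien-1-yl]-2-methoxy-8,8-dimethyl-1,7-bis(3-methylbut-2-en-1-yl)bicyclo[3.3.1]non-2-ene-4,9-dione | CC(C)=CCC/C(C)=C/C[C@]12C[C@H](CC=C(C)C)C(C)(C)[C@](CC=C(C)C)(C(OC)=C(C(=O)c3cccc(O[Si](C)(C)C(C)(C)C)c3)C1=O)C2=O | intermediate
25 | (1S,5S,7S)-5-[(2E)-3,7-dimethylocta-2,6-dien-1-yl]-4-hydroxy-3-(3-hydroxybenzoyl)-8,8-dimethyl-1,7-bis(3-methylbut-2-en-1-yl)bicyclo[3.3.1]non-3-ene-2,9-dione | CC(C)=CCC/C(C)=C/C[C@]12C[C@H](CC=C(C)C)C(C)(C)[C@](CC=C(C)C)(C(=O)C(C(=O)c3cccc(O)c3)=C1O)C2=O | target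

Total step count: 12. Longest linear sequence: 11 steps (steps 1–9, 11 and 12); step 10 prepares the aroyl chloride.

Steps most likely to fail

Step 3 (C-prenylation at C1). The metalation of the hindered tertiary C1–H may be slow, t-BuLi may add to the carboxylate, or the dienyl anion may be alkylated at a terminal carbon because its central carbon carries the tertiary substituent. The fallback reverses the order in which the two adjacent quaternary carbons are made; it sets out from 5 (with commercial 2,6-dimethoxybenzoic acid in place of 1) and comes back at 7. Birch reductive alkylation (Li, NH3/THF, −78 °C; then 5) should give 2,6-dimethoxy-1-(3-methylbut-2-en-1-yl)cyclohexa-2,5-diene-1-carboxylic acid F1, because the carboxylate-stabilised carbanion is alkylated at C1. Arndt–Eistert homologation would follow, through 2,6-dimethoxy-1-(3-methylbut-2-en-1-yl)cyclohexa-2,5-diene-1-carbonyl chloride F2 and 2-diazo-1-[2,6-dimethoxy-1-(3-methylbut-2-en-1-yl)cyclohexa-2,5-dien-1-yl]ethan-1-one F3, whose Wolff rearrangement (PhCO2Ag, Et3N, MeOH) would give methyl [2,6-dimethoxy-1-(3-methylbut-2-en-1-yl)cyclohexa-2,5-dien-1-yl]acetate F4. Two enolate methylations (LiN(i-Pr)2, MeI), through racemic methyl 2-[2,6-dimethoxy-1-(3-methylbut-2-en-1-yl)cyclohexa-2,5-dien-1-yl]propanoate F5, would give methyl 2-[2,6-dimethoxy-1-(3-methylbut-2-en-1-yl)cyclohexa-2,5-dien-1-yl]-2-methylpropanoate F6, and SN2 demethylation with lithium propane-1-thiolate in DMPU would release 7.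

Step 5 (key step). The catalyst may discriminate poorly between the enantiotopic enol ethers, or the carbenoid may be diverted to the prenyl alkene or to the methoxy oxygen. The fallback tames the carbenoid with a second acceptor, the substrate class for which this copper–bis(oxazoline) system is most selective; it sets out from 7 (through 8) and comes back at 11. Condensation of 8 with mesityl methyl sulfone and n-BuLi would give 3-[2,6-dimethoxy-1-(3-methylbut-2-en-1-yl)cyclohexa-2,5-dien-1-yl]-3-methyl-1-(2,4,6-trimethylbenzenesulfonyl)butan-2-one F7. Diazo transfer (4-acetamidobenzenesulfonyl azide, Et3N, MeCN) would give 1-diazo-3-[2,6-dimethoxy-1-(3-methylbut-2-en-1-yl)cyclohexa-2,5-dien-1-yl]-3-methyl-1-(2,4,6-trimethylbenzenesulfonyl)butan-2-one F8. [Cu(MeCN)4]PF6 with (S,S)-t-Bu-BOX (its mirror image if the first run on F8 shows the opposite sense) should then give the 6-(2,4,6-trimethylbenzenesulfonyl)cyclopropane F9, MgI2 the 6-(2,4,6-trimethylbenzenesulfonyl)bicyclononenedione F10, and reductive desulfonylation (SmI2, THF/MeOH, −78 °C) would give 11.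

Step 8 (C4 oxidation). Hydrogen abstraction at the allylic positions of the two prenyl groups, or over-oxidation, may compete with attack at C4. The fallback moves the oxidation two steps earlier, where only one prenyl group and no C7 side chain compete; it sets out from 11 and comes back at 16. The conditions of step 8 applied to 11 should give (1R,5S)-2-methoxy-8,8-dimethyl-1-(3-methylbut-2-en-1-yl)bicyclo[3.3.1]non-2-ene-4,7,9-trione F11. Petasis methylenation of the C7 ketone (more electrophilic than the vinylogous ester carbonyl) would give (1R,5S)-2-methoxy-8,8-dimethyl-7-methylidene-1-(3-methylbut-2-en-1-yl)bicyclo[3.3.1]non-2-ene-4,9-dione F12. Hydroboration with 9-BBN at 0 °C would give (1R,5S,7S)-7-[(9-borabicyclo[3.3.1]nonan-9-yl)methyl]-2-methoxy-8,8-dimethyl-1-(3-methylbut-2-en-1-yl)bicyclo[3.3.1]non-2-ene-4,9-dione F13, and coupling with 13 as in step 7 would give 16.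

Further compounds
F1 | step 3 | 2,6-dimethoxy-1-(3-methylbut-2-en-1-yl)cyclohexa-2,5-diene-1-carboxylic acid | OC(=O)C1(CC=C(C)C)C(OC)=CCC=C1OC
F2 | step 3 | 2,6-dimethoxy-1-(3-methylbut-2-en-1-yl)cyclohexa-2,5-diene-1-carbonyl chloride | ClC(=O)C1(CC=C(C)C)C(OC)=CCC=C1OC
F3 | step 3 | 2-diazo-1-[2,6-dimethoxy-1-(3-methylbut-2-en-1-yl)cyclohexa-2,5-dien-1-yl]ethan-1-one | [N-]=[N+]=CC(=O)C1(CC=C(C)C)C(OC)=CCC=C1OC
F4 | step 3 | methyl [2,6-dimethoxy-1-(3-methylbut-2-en-1-yl)cyclohexa-2,5-dien-1-yl]acetate | COC(=O)CC1(CC=C(C)C)C(OC)=CCC=C1OC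
F5 | step 3 | methyl 2-[2,6-dimethoxy-1-(3-methylbut-2-en-1-yl)cyclohexa-2,5-dien-1-yl]propanoate (racemic) | COC(=O)C(C)C1(CC=C(C)C)C(OC)=CCC=C1OC
F6 | step 3 | methyl 2-[2,6-dimethoxy-1-(3-methylbut-2-en-1-yl)cyclohexa-2,5-dien-1-yl]-2-methylpropanoate | COC(=O)C(C)(C)C1(CC=C(C)C)C(OC)=CCC=C1OC
F7 | step 5 | 3-[2,6-dimethoxy-1-(3-methylbut-2-en-1-yl)cyclohexa-2,5-dien-1-yl]-3-methyl-1-(2,4,6-trimethylbenzenesulfonyl)butan-2-one | CC(C)=CCC1(C(C)(C)C(=O)CS(=O)(=O)c2c(C)cc(C)cc2C)C(OC)=CCC=C1OC
F8 | step 5 | 1-diazo-3-[2,6-dimethoxy-1-(3-methylbut-2-en-1-yl)cyclohexa-2,5-dien-1-yl]-3-methyl-1-(2,4,6-trimethylbenzenesulfonyl)butan-2-one | CC(C)=CCC1(C(C)(C)C(=O)C(=[N+]=[N-])S(=O)(=O)c2c(C)cc(C)cc2C)C(OC)=CCC=C1OC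
F9 | step 5 | 6-(2,4,6-trimethylbenzenesulfonyl)cyclopropane (analogue of 10 with the sulfonyl group on C6) | COC1=CC[C@@H]2[C@]3(S(=O)(=O)c4c(C)cc(C)cc4C)C(=O)C(C)(C)[C@@]1(CC=C(C)C)[C@]23OC
F10 | step 5 | 6-(2,4,6-trimethylbenzenesulfonyl)bicyclononenedione (analogue of 11 with the sulfonyl group on C6, C6 epimers) | [C@H]12C(S(=O)(=O)c3c(C)cc(C)cc3C)C(=O)C(C)(C)[C@](CC=C(C)C)(C(OC)=CC1)C2=O
F11 | step 8 | (1R,5S)-2-methoxy-8,8-dimethyl-1-(3-methylbut-2-en-1-yl)bicyclo[3.3.1]non-2-ene-4,7,9-trione | [C@H]12CC(=O)C(C)(C)[C@](CC=C(C)C)(C(OC)=CC1=O)C2=O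
F12 | step 8 | (1R,5S)-2-methoxy-8,8-dimethyl-7-methylidene-1-(3-methylbut-2-en-1-yl)bicyclo[3.3.1]non-2-ene-4,9-dione | [C@H]12CC(=C)C(C)(C)[C@](CC=C(C)C)(C(OC)=CC1=O)C2=O
F13 | step 8 | (1R,5S,7S)-7-[(9-borabicyclo[3.3.1]nonan-9-yl)methyl]-2-methoxy-8,8-dimethyl-1-(3-methylbut-2-en-1-yl)bicyclo[3.3.1]non-2-ene-4,9-dione | [C@H]12C[C@H](CB3C4CCCC3CCC4)C(C)(C)[C@](CC=C(C)C)(C(OC)=CC1=O)C2=O
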